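## Retrosynthetic overview

1. γ-Lactone (last ring): cut C11–C12 to a 7-ethynyl-6-hydroxycyclodecene triol mono-isobutyrate plus CO. The enabling feature is the 3-butyn-1-ol array O6–C6–C7–C11≡C13 on the ten-membered ring (C6–OH and C7–ethynyl trans and adjacent, O8 already acylated, O3 and O10 too remote for a five-membered ring).
2. Ten-membered carbocycle: C3–C4 by intramolecular Nozaki–Hiyama–Kishi coupling of a (Z)-iodoalkene with the C3 aldehyde. C3 is then fixed by oxidation and CBS reduction.
3. C6 and C7: anti-selective allenylboration of (Z)-3-iodobut-2-enal with an axially chiral allenyl-Bpin. Axis and C8–O come from a cis-alkynyl oxirane (temporary ring) by Cu-catalysed anti-SN2′ borylation.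
4. cis-Alkynyl oxirane: Sharpless epoxidation of a (Z)-allylic alcohol, oxidation, Ohira–Bestmann alkynylation. C10 carbinol: Sharpless epoxidation of geraniol, then Red-Al.
5. Ring order: oxirane (opened in step 10) → cyclodecene (step 17) → α-methylene-γ-butyrolactone (step 21).

Key step: step 21

Remark (numbering): germacrane numbering is used for positions: ring C1–C10, C14 = methyl on C10, C15 = methyl on C4, C11/C13 = alkyne (later methylene) carbons, C12 = lactone carbonyl. The target is (3S,6R,7R,8R,10S), 4Z.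

Remark (assumption): the Cu–boryl opening of the alkynyl oxirane is taken to follow the anti-SN2′ course known for propargylic carbonates and oxiranes. This is what links the cis-oxirane to the required allene axis.

## Route

Step 1
Reactants: 1 geraniol
Product: 2 (2S,3S)-2,3-epoxygeraniol
Conditions: Ti(OiPr)4 (5 mol%), L-(+)-DET (7 mol%), t-BuOOH, 4 Å MS, CH2Cl2, −20 °C
Reagents that add atoms: tert-butyl hydroperoxide, CC(C)(C)OO
Why: Katsuki–Sharpless asymmetric epoxidation of an allylic alcohol; L-(+)-tartrate directs oxygen to the face that gives the (2S,3S)-oxirane, whose C3 becomes the (S)-configured tertiary carbinol C10 of the target.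

Step 2
Reactants: 2 (2S,3S)-2,3-epoxygeraniol
Product: 3 (3S)-3,7-dimethyloct-6-ene-1,3-diol
Conditions: Red-Al, THF, 0 °C → rt; Rochelle salt
Reagents that add atoms: none
Why: Hydroxyl-directed Red-Al opening of a 2,3-epoxy alcohol delivers hydride intramolecularly to C2 (the future C9), so the tertiary C–O bond and its configuration are untouched and the 1,3-diol results.

Step 3
Reactants: 3 (3S)-3,7-dimethyloct-6-ene-1,3-diol
Product: 4 bis(triethylsilyl) ether of 3
Conditions: TESOTf (2.5 equiv), 2,6-lutidine, CH2Cl2, −78 → 0 °C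
Reagents that add atoms: triethylsilyl trifluoromethanesulfonate, CC[Si](CC)(CC)OS(=O)(=O)C(F)(F)F
Why: Silyl triflate with 2,6-lutidine is the standard way to cap a tertiary alcohol; the primary ether formed alongside is removed in step 4 and no stereocentre is touched.

Step 4
Reactants: 4 bis(triethylsilyl) ether
Product: 5 (3S)-3,7-dimethyl-3-(triethylsilyloxy)oct-6-enal
Conditions: (COCl)2, DMSO, CH2Cl2, −78 → −35 °C; Et3N, −78 °C → rt
Reagents that add atoms: none
Why: Swern oxidation in which the primary triethylsilyl ether is cleaved in situ by the chlorosulfonium salt and oxidised directly to the aldehyde, while the hindered tertiary silyl ether survives (known oxidative deprotection of primary TES ethers).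

Step 5
Reactants: 5 (3S)-3,7-dimethyl-3-(triethylsilyloxy)oct-6-enal
Product: 6 methyl (2Z,5S)-5,9-dimethyl-5-(triethylsilyloxy)deca-2,8-dienoate
Conditions: (CF3CH2O)2P(O)CH2CO2Me, KHMDS, 18-crown-6, THF, −78 °C
Reagents that add atoms: methyl bis(2,2,2-trifluoroethyl)phosphonoacetate, COC(=O)CP(=O)(OCC(F)(F)F)OCC(F)(F)F
Why: Still–Gennari variant of the Horner–Wadsworth–Emmons olefination; the trifluoroethyl phosphonate with a dissociated potassium counter-ion eliminates under kinetic control to the (Z)-enoate, the geometry that later gives the cis-oxirane.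

Step 6
Reactants: 6 (Z)-enoate
Product: 7 (2Z,5S)-5,9-dimethyl-5-(triethylsilyloxy)deca-2,8-dien-1-ol
Conditions: DIBAL-H (2.2 equiv), CH2Cl2, −78 °C; Rochelle salt
Reagents that add atoms: none
Why: DIBAL-H 1,2-reduction of the enoate to the allylic alcohol at low temperature, with retention of the Z geometry.

Step 7
Reactants: 7 (Z)-allylic alcohol
Product: 8 cis-epoxy alcohol (2S,3R)
Conditions: Ti(OiPr)4 (1.0 equiv), L-(+)-DET (1.2 equiv), t-BuOOH, 4 Å MS, CH2Cl2, −20 °C
Reagents that add atoms: tert-butyl hydroperoxide, CC(C)(C)OO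
Why: Katsuki–Sharpless epoxidation of a (Z)-allylic alcohol (stoichiometric titanium–tartrate because Z substrates react slowly); L-(+)-tartrate should give the (2S,3R) cis-epoxy alcohol under reagent control, which sets the permanent C8–O stereocentre and the temporary C7–O centre.

Step 8
Reactants: 8 cis-epoxy alcohol
Product: 9 cis-epoxy aldehyde
Conditions: Dess–Martin periodinane, NaHCO3, CH2Cl2, 0 °C → rt
Reagents that add atoms: none
Why: Buffered Dess–Martin oxidation of a primary alcohol; the oxirane α-C–H is not enolised under these conditions, so the cis-epoxy aldehyde should keep its configuration.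

Step 9
Reactants: 9 cis-epoxy aldehyde
Product: 10 cis-alkynyl oxirane
Conditions: dimethyl (1-diazo-2-oxopropyl)phosphonate, K2CO3, MeOH, 0 °C → rt
Reagents that add atoms: dimethyl (1-diazo-2-oxopropyl)phosphonate, COP(=O)(OC)C(=[N+]=[N-])C(C)=O
Why: Seyferth–Gilbert homologation with the Ohira–Bestmann reagent converts the aldehyde into the terminal alkyne (C11≡C13) under mild K2CO3/MeOH conditions without touching the oxirane.

Step 10
Reactants: 10 cis-alkynyl oxirane
Product: 11 (aS)-allenylboronate alcohol
Conditions: B2pin2 (1.3 equiv), CuCl (10 mol%), PCy3 (12 mol%), KOt-Bu (20 mol%), MeOH (2 equiv), THF, 0 °C → rt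
Reagents that add atoms: bis(pinacolato)diboron, CC1(C)OB(OC1(C)C)B1OC(C)(C)C(C)(C)O1
Why: Copper-catalysed borylative SN2′ opening of a propargylic oxirane (borylcupration with boron on the terminal carbon, then anti β-oxygen elimination); the anti course transfers the C7 central chirality to the (aS) allene axis while the C8–O bond keeps its configuration, and boron, unlike zinc or indium, does not expel the neighbouring oxygen.

Step 11
Reactants: 11 (aS)-allenylboronate alcohol
Product: 12 (aS)-allenylboronate isobutyrate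
Conditions: i-PrCOCl, pyridine, DMAP (cat.), CH2Cl2, 0 °C
Reagents that add atoms: 2-methylpropanoyl chloride, CC(C)C(Cl)=O
Why: DMAP-catalysed acylation of the only free hydroxyl places the isobutyrate of the target on O8 before O6 exists, with retention at C8.

Step 12
Reactants: 13 but-2-yn-1-ol
Product: 15 (Z)-3-iodobut-2-en-1-ol, via cyclic alkenylalanate 14 (not isolated)
Conditions: Red-Al, THF, 0 °C → rt; then I2, THF, −78 → 0 °C
Reagents that add atoms: iodine, II
Why: Hydroxyl-directed trans-hydroalumination of the propargylic alcohol places aluminium on C3 in a five-membered alanate, and iodinolysis with retention gives the (Z)-3-iodoalkenol, which fixes the future C4=C5 geometry.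

Step 13
Reactants: 15 (Z)-3-iodobut-2-en-1-ol
Product: 16 (Z)-3-iodobut-2-enal
Conditions: activated MnO2, CH2Cl2, rt, dark; used at once
Reagents that add atoms: none
Why: Allylic oxidation with activated MnO2 under neutral conditions should give the enal without Z→E isomerisation of the β-iodo enal.

Step 14
Reactants: 12 (aS)-allenylboronate isobutyrate; 16 (Z)-3-iodobut-2-enal
Product: 18 anti-homopropargylic alcohol, via pinacol borate ester 17 (not isolated)
Conditions: toluene (1 M), 4 Å MS, rt → 40 °C, dark; pH 7 buffer work-up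
Reagents that add atoms: none
Why: Allenylboration (SE2′) through a closed six-membered transition state: the boron-bound aldehyde attacks C7 on the boron-bearing face of the allene, so the axis is transferred to the C7 centre, and the orientation with the alkenyl group away from the C8 branch gives the anti homopropargylic alcohol, which sets C6; the borate 17 hydrolyses on work-up.

Step 15
Reactants: 18 anti-homopropargylic alcohol
Product: 19 C6 triethylsilyl ether
Conditions: TESOTf, 2,6-lutidine, CH2Cl2, −78 °C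
Reagents that add atoms: triethylsilyl trifluoromethanesulfonate, CC[Si](CC)(CC)OS(=O)(=O)C(F)(F)F
Why: Standard silylation of the hindered secondary allylic alcohol under non-basic conditions that do not promote O8→O6 acyl migration; it keeps O6 apart from O3 during the later oxidation and reduction at C3.

Step 16
Reactants: 19 C6 triethylsilyl ether
Product: 21 C3 aldehyde, via vicinal diol 20 (not isolated)
Conditions: OsO4 (2 mol%), NaIO4 (4 equiv), 2,6-lutidine, dioxane/H2O 3:1, rt
Reagents that add atoms: osmium tetroxide (catalytic oxygen carrier), O=[Os](=O)(=O)=O; sodium periodate (terminal oxidant), [Na+].[O-]I(=O)(=O)=O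
Why: Lemieux–Johnson oxidation: OsO4 dihydroxylates the electron-rich trisubstituted alkene much faster than the iodoalkene and does not touch the alkyne, and periodate cleaves the diol 20 to the C3 aldehyde with loss of acetone.

Step 17
Reactants: 21 C3 aldehyde
Product: 22 ten-membered allylic alcohol (C3 epimers)
Conditions: CrCl2 (10 equiv), NiCl2 (0.1 equiv), DMSO/THF 3:1, rt, 2 mM, slow addition
Reagents that add atoms: none
Why: Nozaki–Hiyama–Kishi reaction under high dilution: nickel(0) inserts into the C–I bond, transmetalation gives the alkenylchromium(III) species with retention of the Z geometry, and this adds chemoselectively to the aldehyde to close the ring at C3–C4; the C3 carbinol forms without reliable control and is corrected in steps 18 and 19.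

Step 18
Reactants: 22 ten-membered allylic alcohol (C3 epimers)
Product: 23 ten-membered (Z)-enone
Conditions: Dess–Martin periodinane, NaHCO3, CH2Cl2, 0 °C
Reagents that add atoms: none
Why: Dess–Martin oxidation of the allylic alcohol converges both C3 epimers to one enone, whose ring-cis C4=C5 bond is held by the ten-membered ring.

Step 19
Reactants: 23 ten-membered (Z)-enone
Product: 24 (3S)-allylic alcohol
Conditions: (R)-2-methyl-CBS-oxazaborolidine (1.0 equiv), catecholborane (2.5 equiv), toluene, −78 → −40 °C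
Reagents that add atoms: none
Why: Corey–Bakshi–Shibata reduction: with the (R)-oxazaborolidine the α-methylalkenyl arm acts as the large group and the C2 methylene as the small one, so hydride should arrive on the face that gives the (3S)-carbinol under reagent control, and catecholborane at low temperature leaves the alkyne and ester alone.

Step 20
Reactants: 24 (3S)-allylic alcohol
Product: 25 ethynyl triol mono-isobutyrate
Conditions: HF·pyridine, pyridine, THF, 0 °C → rt
Reagents that add atoms: none
Why: Fluoride-mediated cleavage of both triethylsilyl ethers with pyridine-buffered HF·pyridine, conditions under which the isobutyrate should neither hydrolyse nor migrate to O6.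

Step 21
Reactants: 25 ethynyl triol mono-isobutyrate
Product: 28 CNP0163972.1, via alkoxycarbonylpalladium chloride 26 (not isolated), via vinylpalladium lactone 27 (not isolated)
Conditions: PdCl2 (5 mol%), PPh3 (10 mol%), anhydrous SnCl2 (5 mol%), CO (7 atm), MeCN, 70 °C
Reagents that add atoms: carbon monoxide, [C-]#[O+]
Why: The C6 hydroxyl and CO give the alkoxycarbonyl–Pd(II) species 26, whose Pd–C(=O)O unit adds syn across C11≡C13 so that the ring is closed by the new C11–C12 bond, and protonolysis of the vinyl–Pd bond of 27 by the HCl released in the first stage returns Pd(II) and leaves the exocyclic methylene. The closest known reaction type is the PdCl2/SnCl2/PPh3-catalysed cyclocarbonylation of 3-butyn-1-ols, including trans-2-ethynylcycloalkanols, to α-methylene-γ-butyrolactones. The five-membered ring closes in a 5-exo-dig mode onto the internal alkyne carbon, the only regiochemistry the O–C6–C7 tether allows. No new stereocentre is formed: C6 and C7 are not touched, so the trans ring fusion is the one set in step 14, and the new alkene is a terminal methylene without geometry. The step needs chemoselectivity among three free hydroxyls and against the allylic C–O bonds: O8 is blocked as the isobutyrate, O3 and O10 could only close eight- and seven-membered rings, and the base-free Pd(II) manifold should keep allylic ionisation and acyl migration slow. In one operation the last carbon (C12), the O–C12 and C11–C12 bonds, the lactone ring and the conjugated methylene are installed on an unprotected substrate, so the Michael acceptor never has to survive another step.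

## Compound list

1 | geraniol, (2E)-3,7-dimethylocta-2,6-dien-1-ol | CC(C)=CCC/C(C)=C/CO | starting material
2 | (2S,3S)-2,3-epoxygeraniol, [(2S,3S)-3-methyl-3-(4-methylpent-3-en-1-yl)oxiran-2-yl]methanol | CC(C)=CCC[C@]1(C)O[C@H]1CO | intermediate
3 | (3S)-3,7-dimethyloct-6-ene-1,3-diol | CC(C)=CCC[C@](C)(O)CCO | intermediate
4 | (3S)-3,7-dimethyl-1,3-bis(triethylsilyloxy)oct-6-ene | CC(C)=CCC[C@](C)(O[Si](CC)(CC)CC)CCO[Si](CC)(CC)CC | intermediate
5 | (3S)-3,7-dimethyl-3-(triethylsilyloxy)oct-6-enal | CC(C)=CCC[C@](C)(O[Si](CC)(CC)CC)CC=O | intermediate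
6 | methyl (2Z,5S)-5,9-dimethyl-5-(triethylsilyloxy)deca-2,8-dienoate | CC(C)=CCC[C@](C)(O[Si](CC)(CC)CC)C/C=C\C(=O)OC | intermediate
7 | (2Z,5S)-5,9-dimethyl-5-(triethylsilyloxy)deca-2,8-dien-1-ol | CC(C)=CCC[C@](C)(O[Si](CC)(CC)CC)C/C=C\CO | intermediate
8 | {(2S,3R)-3-[(2S)-2,6-dimethyl-2-(triethylsilyloxy)hept-5-en-1-yl]oxiran-2-yl}methanol (cis-oxirane) | CC(C)=CCC[C@](C)(O[Si](CC)(CC)CC)C[C@H]1O[C@H]1CO | intermediate
9 | (2R,3R)-3-[(2S)-2,6-dimethyl-2-(triethylsilyloxy)hept-5-en-1-yl]oxirane-2-carbaldehyde (cis-oxirane) | CC(C)=CCC[C@](C)(O[Si](CC)(CC)CC)C[C@H]1O[C@H]1C=O | intermediate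
10 | (2R,3S)-2-[(2S)-2,6-dimethyl-2-(triethylsilyloxy)hept-5-en-1-yl]-3-ethynyloxirane (cis-oxirane) | CC(C)=CCC[C@](C)(O[Si](CC)(CC)CC)C[C@H]1O[C@H]1C#C | intermediate
11 | (aS,4R,6S)-6,10-dimethyl-1-(4,4,5,5-tetramethyl-1,3,2-dioxaborolan-2-yl)-6-(triethylsilyloxy)undeca-1,2,9-trien-4-ol | CC(C)=CCC[C@](C)(O[Si](CC)(CC)CC)C[C@@H](O)C([H])=[C@@]=C([H])B1OC(C)(C)C(C)(C)O1 | intermediate
12 | (aS,4R,6S)-6,10-dimethyl-1-(4,4,5,5-tetramethyl-1,3,2-dioxaborolan-2-yl)-6-(triethylsilyloxy)undeca-1,2,9-trien-4-yl 2-methylpropanoate | CC(C)=CCC[C@](C)(O[Si](CC)(CC)CC)C[C@@H](OC(=O)C(C)C)C([H])=[C@@]=C([H])B1OC(C)(C)C(C)(C)O1 | intermediate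
13 | but-2-yn-1-ol | CC#CCO | starting material
14 | sodium cyclic (Z)-alkenylalanate: 2,2-bis(2-methoxyethoxy)-3-methyl-2,5-dihydro-1,2-oxaluminol-2-uide | CC1=CCO[Al-]1(OCCOC)OCCOC.[Na+] | intermediate (not isolated)
15 | (Z)-3-iodobut-2-en-1-ol | C/C(I)=C/CO | intermediate
16 | (Z)-3-iodobut-2-enal | C/C(I)=C/C=O | intermediate
17 | O6-pinacolboryl ether (borate ester) of 18 | CC(C)=CCC[C@](C)(O[Si](CC)(CC)CC)C[C@@H](OC(=O)C(C)C)[C@@H](C#C)[C@H](OB1OC(C)(C)C(C)(C)O1)/C=C(/C)I | intermediate (not isolated)
18 | (2Z,4S,5S,6R,8S)-5-ethynyl-4-hydroxy-2-iodo-8,12-dimethyl-8-(triethylsilyloxy)trideca-2,11-dien-6-yl 2-methylpropanoate | CC(C)=CCC[C@](C)(O[Si](CC)(CC)CC)C[C@@H](OC(=O)C(C)C)[C@@H](C#C)[C@H](O)/C=C(/C)I | intermediate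
19 | (2Z,4S,5R,6R,8S)-5-ethynyl-2-iodo-8,12-dimethyl-4,8-bis(triethylsilyloxy)trideca-2,11-dien-6-yl 2-methylpropanoate | CC(C)=CCC[C@](C)(O[Si](CC)(CC)CC)C[C@@H](OC(=O)C(C)C)[C@@H](C#C)[C@H](O[Si](CC)(CC)CC)/C=C(/C)I | intermediate
20 | 11,12-diol of 19 (mixture at the new secondary carbinol) | CC(C)(O)C(O)CC[C@](C)(O[Si](CC)(CC)CC)C[C@@H](OC(=O)C(C)C)[C@@H](C#C)[C@H](O[Si](CC)(CC)CC)/C=C(/C)I | intermediate (not isolated)
21 | (4S,6R,7R,8S,9Z)-7-ethynyl-10-iodo-4-methyl-1-oxo-4,8-bis(triethylsilyloxy)undec-9-en-6-yl 2-methylpropanoate | O=CCC[C@](C)(O[Si](CC)(CC)CC)C[C@@H](OC(=O)C(C)C)[C@@H](C#C)[C@H](O[Si](CC)(CC)CC)/C=C(/C)I | intermediate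
22 | (1R,2R,3R,4Z,9S)-2-ethynyl-6-hydroxy-5,9-dimethyl-3,9-bis(triethylsilyloxy)cyclodec-4-en-1-yl 2-methylpropanoate, both epimers at ring C6 (target C3) | C#C[C@H]1[C@H](O[Si](CC)(CC)CC)/C=C(/C)C(O)CC[C@](C)(O[Si](CC)(CC)CC)C[C@H]1OC(=O)C(C)C | intermediate
23 | (1R,2R,3R,4Z,9S)-2-ethynyl-5,9-dimethyl-6-oxo-3,9-bis(triethylsilyloxy)cyclodec-4-en-1-yl 2-methylpropanoate | C#C[C@H]1[C@H](O[Si](CC)(CC)CC)/C=C(/C)C(=O)CC[C@](C)(O[Si](CC)(CC)CC)C[C@H]1OC(=O)C(C)C | intermediate
24 | (1R,2R,3R,4Z,6S,9S)-2-ethynyl-6-hydroxy-5,9-dimethyl-3,9-bis(triethylsilyloxy)cyclodec-4-en-1-yl 2-methylpropanoate | C#C[C@H]1[C@H](O[Si](CC)(CC)CC)/C=C(/C)[C@@H](O)CC[C@](C)(O[Si](CC)(CC)CC)C[C@H]1OC(=O)C(C)C | intermediate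
25 | (1R,2S,3R,4Z,6S,9S)-2-ethynyl-3,6,9-trihydroxy-5,9-dimethylcyclodec-4-en-1-yl 2-methylpropanoate | C#C[C@H]1[C@H](O)/C=C(/C)[C@@H](O)CC[C@](C)(O)C[C@H]1OC(=O)C(C)C | intermediate
26 | chloro(alkoxycarbonyl)palladium(II) species on O6 of 25 (PPh3 ligands not written) | C#C[C@H]1[C@H](OC(=O)[Pd]Cl)/C=C(/C)[C@@H](O)CC[C@](C)(O)C[C@H]1OC(=O)C(C)C | intermediate (not isolated)
27 | (Z)-σ-vinylpalladium chloride of the closed lactone, Pd on C13 cis to C12 (PPh3 ligands not written) | Cl[Pd]/C=C1\C(=O)O[C@@H]2/C=C(/C)[C@@H](O)CC[C@](C)(O)C[C@@H](OC(=O)C(C)C)[C@@H]12 | intermediate (not isolated)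
28 | CNP0163972.1, (3aR,4R,6S,9S,10Z,11aR)-6,9-dihydroxy-6,10-dimethyl-3-methylidene-2-oxo-2,3,3a,4,5,6,7,8,9,11a-decahydrocyclodeca[b]furan-4-yl 2-methylpropanoate | C=C1C(=O)O[C@@H]2/C=C(/C)[C@@H](O)CC[C@](C)(O)C[C@@H](OC(=O)C(C)C)[C@@H]12 | target

## Step count and risks

Total step count: 21. Longest linear sequence: 19 steps (geraniol to target, steps 1–11 and 14–21); steps 12–13 are the two-step side branch to the iodo enal.

**Risk 1, step 10 (borylative opening).** The terminal alkyne may be deprotonated to a copper acetylide, the allene may be borylated a second time or protodeborylated, or the anti course may be incomplete, which would erode the C7 configuration set in step 14.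
Fallback, from 10 and back at 18: the alkyne of 10 is capped (LiHMDS, TMSCl, THF, −78 °C) to give the C-silyl alkynyl oxirane F1, an internal alkyne and thus the substrate class on which the borylative opening is established. The same Cu/B2pin2 conditions should give the 1-silyl allenylboronate alcohol F2, and acylation as in step 11 its isobutyrate F3. Allenylboration of 16 with F3 should give the C-silyl homopropargylic alcohol F4. Silver nitrate-catalysed protodesilylation (2,6-lutidine, acetone/H2O) of F4 returns to 18.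

**Risk 2, step 17 (ring closure).** Closing a ten-membered ring may lose to intermolecular coupling, the C–I bond may be reduced, and nickel may engage the terminal alkyne.
Fallback, from 21 and back at 23: the same bond is closed at the ketone oxidation level by reductive acyl cross-coupling. Pinnick oxidation of 21 (NaClO2, NaH2PO4, 2-methyl-2-butene) gives the carboxylic acid F5. 2,2′-Dipyridyl disulfide/PPh3 converts it into the S-(2-pyridyl) thioester F6. Nickel/zirconium-mediated ketone synthesis (NiBr2·dtbbpy cat., Cp2ZrCl2, Zn, DMI/THF, high dilution) should then join the iodoalkene to the thioester and give enone 23 directly, without 22 and step 18.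

**Risk 3, step 21 (key step).** The alkoxycarbonyl–palladium species may not form or may not insert the alkyne, or the Lewis-acidic medium may ionise the allylic C3/C6 hydroxyls or cause O8→O6 acyl shift.
Fallback, from 25 and back at 28: the carbonyl is brought in through a 2-iodoalkene. Ruthenium-catalysed Markovnikov hydrosilylation of 25 ([Cp*Ru(MeCN)3]PF6, Et3SiH, CH2Cl2, 0 °C) should give the α-vinylsilane F7. Iododesilylation (NIS, HFIP, 0 °C) gives the 2-iodoalkene F8. Palladium-catalysed carbonylative lactonisation (Pd(PPh3)4, CO 1 atm, K2CO3, THF, 50 °C) should give 28. In this variant CO inserts into the C11–Pd bond first and the ring is closed by acylation of O6.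

## Further compounds

F1 | step 10 | (2R,3S)-2-[(2S)-2,6-dimethyl-2-(triethylsilyloxy)hept-5-en-1-yl]-3-[(trimethylsilyl)ethynyl]oxirane | CC(C)=CCC[C@](C)(O[Si](CC)(CC)CC)C[C@H]1O[C@H]1C#C[Si](C)(C)C
F2 | step 10 | (aR,4R,6S)-6,10-dimethyl-1-(pinacolboryl)-6-(triethylsilyloxy)-1-(trimethylsilyl)undeca-1,2,9-trien-4-ol | CC(C)=CCC[C@](C)(O[Si](CC)(CC)CC)C[C@@H](O)C([H])=[C@@]=C([Si](C)(C)C)B1OC(C)(C)C(C)(C)O1
F3 | step 10 | 2-methylpropanoate of F2 | CC(C)=CCC[C@](C)(O[Si](CC)(CC)CC)C[C@@H](OC(=O)C(C)C)C([H])=[C@@]=C([Si](C)(C)C)B1OC(C)(C)C(C)(C)O1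
F4 | step 10 | (2Z,4S,5S,6R,8S)-4-hydroxy-2-iodo-8,12-dimethyl-8-(triethylsilyloxy)-5-[(trimethylsilyl)ethynyl]trideca-2,11-dien-6-yl 2-methylpropanoate | CC(C)=CCC[C@](C)(O[Si](CC)(CC)CC)C[C@@H](OC(=O)C(C)C)[C@@H](C#C[Si](C)(C)C)[C@H](O)/C=C(/C)I
F5 | step 17 | (4S,6R,7R,8S,9Z)-7-ethynyl-10-iodo-4-methyl-6-(2-methylpropanoyloxy)-4,8-bis(triethylsilyloxy)undec-9-enoic acid | OC(=O)CC[C@](C)(O[Si](CC)(CC)CC)C[C@@H](OC(=O)C(C)C)[C@@H](C#C)[C@H](O[Si](CC)(CC)CC)/C=C(/C)I
F6 | step 17 | S-(pyridin-2-yl) thioester of F5 | O=C(Sc1ccccn1)CC[C@](C)(O[Si](CC)(CC)CC)C[C@@H](OC(=O)C(C)C)[C@@H](C#C)[C@H](O[Si](CC)(CC)CC)/C=C(/C)I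
F7 | step 21 | (1R,2S,3R,4Z,6S,9S)-3,6,9-trihydroxy-5,9-dimethyl-2-[1-(triethylsilyl)ethenyl]cyclodec-4-en-1-yl 2-methylpropanoate | C=C([Si](CC)(CC)CC)[C@H]1[C@H](O)/C=C(/C)[C@@H](O)CC[C@](C)(O)C[C@H]1OC(=O)C(C)C
F8 | step 21 | (1R,2S,3R,4Z,6S,9S)-3,6,9-trihydroxy-2-(1-iodoethenyl)-5,9-dimethylcyclodec-4-en-1-yl 2-methylpropanoate | C=C(I)[C@H]1[C@H](O)/C=C(/C)[C@@H](O)CC[C@](C)(O)C[C@H]1OC(=O)C(C)C
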